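Ring A is not coupled as an arene; it is grown on the crowded ring B oxygen. C1 of ring A (the hydroxyl carbon) and C2 (the carbon carrying the ether oxygen) correspond to the ketone and the α-carbon of an acetoacetate, so the ring B oxygen, flanked by Br and OMe, needs only an SN2 alkylation. The key step then combines this α-aryloxy β-keto ester, ethyl 2-(3,5,6-tribromo-2-methoxyphenoxy)-3-oxobutanoate, with acrolein: conjugate addition makes C2–C3, aldol condensation makes C5–C6 and closes ring A as a cyclohexenone. Loss of the ester, dehydrogenation, bromination para to the new hydroxyl and O-demethylation complete the target.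

Key step: step 5

Remark: the target is achiral; every stereocentre on the route is transient, is formed as a racemate (or a diastereomer mixture) and disappears when ring A is aromatized, so all SMILES are given without stereodescriptors.

Step 1
Reactants: 1 2-bromo-6-hydroxybenzaldehyde
Product: 2 3,5,6-tribromo-2-hydroxybenzaldehyde
Conditions: Br2 (2.2 equiv), AcOH, rt
Reagents that add atoms: bromine, BrBr
Why: Electrophilic aromatic bromination; the hydroxyl directs to its free ortho and para carbons (C3 and C5), which are also meta to the formyl group and para/ortho to the bromine already present, so all three substituents converge on the same two positions and C4 should stay unsubstituted.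

Step 2
Reactants: 2 3,5,6-tribromo-2-hydroxybenzaldehyde
Product: 3 3,5,6-tribromo-2-methoxybenzaldehyde
Conditions: MeI, K2CO3, DMF, rt
Reagents that add atoms: iodomethane, CI
Why: Williamson ether synthesis; the acidic phenol is deprotonated by carbonate and the small methyl iodide should react by SN2 even at a phenoxide with two ortho substituents.

Step 3
Reactants: 3 3,5,6-tribromo-2-methoxybenzaldehyde
Product: 5 3,5,6-tribromo-2-methoxyphenol, via aryl formate 4 (not isolated)
Conditions: mCPBA (1.5 equiv), CH2Cl2, 40 °C; then HCl (cat.), MeOH, rt
Reagents that add atoms: 3-chloroperoxybenzoic acid (mCPBA), OOC(=O)c1cccc(Cl)c1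
Why: Baeyer–Villiger oxidation of an ortho-alkoxy benzaldehyde (Dakin-type), in which the aryl group, supported by the ortho methoxy donor, should migrate in the Criegee adduct in preference to hydride, followed by acid-catalysed methanolysis of the formate.

Step 4
Reactants: 5 3,5,6-tribromo-2-methoxyphenol; 6 ethyl 2-chloroacetoacetate (ethyl 2-chloro-3-oxobutanoate)
Product: 7 ethyl 2-(3,5,6-tribromo-2-methoxyphenoxy)-3-oxobutanoate (racemic, enolizable)
Conditions: K2CO3, KI (cat.), acetone, reflux
Reagents that add atoms: none
Why: Williamson-type O-alkylation; the hard phenoxide oxygen displaces chloride by SN2 at a carbon activated by two flanking carbonyl groups, the usual entry to 2-aryloxy acetoacetates.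

Step 5
Reactants: 7 ethyl 2-(3,5,6-tribromo-2-methoxyphenoxy)-3-oxobutanoate; 8 acrolein (prop-2-enal)
Product: 11 ethyl 1-(3,5,6-tribromo-2-methoxyphenoxy)-2-oxocyclohex-3-ene-1-carboxylate (racemic), via keto aldehyde 9 (not isolated), via cyclic aldol 10 (not isolated)
Conditions: 8 (1.5 equiv), Et3N (10 mol%), CH2Cl2, 0 °C to rt; evaporate; then p-TsOH·H2O (10 mol%), toluene, 80 °C
Reagents that add atoms: none
Why: Triethylamine forms the stabilized enolate of 7, which adds in a Michael reaction to the β-carbon of 8 (bond C2–C3 of ring A) to give keto aldehyde 9; under acid the enol of the methyl ketone attacks the aldehyde (bond C5–C6) and the aldol 10 loses water to the conjugated enone 11. The closest known reaction type is the Robinson-type annulation of an α-substituted β-keto ester with an enal, that is, Michael addition followed by aldol condensation. Ring A closes in a 6-(enolendo)-exo-trig mode. The quaternary carbon and the carbinol carbon of 10 are formed without any controlling element, as a racemate and a diastereomer mixture, and need none because both become sp2 carbons of ring A later. Regioselectivity for the aryloxy-bearing carbon over the acetyl methyl follows from acidity, since only that carbon lies between the ketone and the ester and only its enolate is present under amine catalysis; the aldol direction is fixed by the tether, because attack of the aldehyde α-carbon on the ketone would close a four-membered ring. Both carbons ortho to the ring B oxygen are substituted, so the acid cannot divert the aryloxy ketone into a benzofuran.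

Step 6
Reactants: 11 ethyl 1-(3,5,6-tribromo-2-methoxyphenoxy)-2-oxocyclohex-3-ene-1-carboxylate
Product: 12 6-(3,5,6-tribromo-2-methoxyphenoxy)cyclohex-2-en-1-one (racemic)
Conditions: LiCl, H2O (2 equiv), DMSO, 150 °C
Reagents that add atoms: none
Why: Krapcho dealkoxycarbonylation, in which chloride removes the ethyl group by SN2, the β-keto carboxylate loses CO2 and water protonates the enolate; this near-neutral process avoids the retro-Claisen ring opening that hydroxide could cause at a non-enolizable β-keto ester, and the new stereocentre forms as a racemate that the next step removes.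

Step 7
Reactants: 12 6-(3,5,6-tribromo-2-methoxyphenoxy)cyclohex-2-en-1-one
Product: 13 2-(3,5,6-tribromo-2-methoxyphenoxy)phenol
Conditions: I2 (20 mol%), DMSO, 90 °C
Reagents that add atoms: none
Why: Iodine-catalysed dehydrogenative aromatization of a cyclohexenone: iodination of the enol at the aryloxy-bearing carbon, loss of HI to the cross-conjugated dienone and tautomerization should give the phenol, while DMSO reoxidizes HI to I2 and the aryl bromides stay untouched because no transition metal is present.

Step 8
Reactants: 13 2-(3,5,6-tribromo-2-methoxyphenoxy)phenol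
Product: 14 4-bromo-2-(3,5,6-tribromo-2-methoxyphenoxy)phenol
Conditions: NBS (1.0 equiv), MeCN, −20 to 0 °C
Reagents that add atoms: N-bromosuccinimide, O=C1CCC(=O)N1Br
Why: Electrophilic aromatic bromination; the free hydroxyl is the strongest donor and directs to its para carbon C4 of ring A, with the ortho carbon C6 as the minor competitor held back by low temperature and a polar solvent, whereas ring B carries three bromines and no free hydroxyl and should not react.

Step 9
Reactants: 14 4-bromo-2-(3,5,6-tribromo-2-methoxyphenoxy)phenol
Product: 15 3,4,6-tribromo-2-(5-bromo-2-hydroxyphenoxy)phenol (target)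
Conditions: BBr3 (3 equiv), CH2Cl2, −78 °C to rt; then H2O
Reagents that add atoms: none
Why: Lewis-acid cleavage of an aryl methyl ether, in which BBr3 coordinates the methoxy oxygen and bromide removes the methyl group by SN2; the diaryl ether offers no sp3 carbon for attack and the aryl bromides are inert, and aqueous work-up hydrolyses the aryl borates.

Compound list
1 | 2-bromo-6-hydroxybenzaldehyde | O=Cc1c(O)cccc1Br | starting material
2 | 3,5,6-tribromo-2-hydroxybenzaldehyde | O=Cc1c(O)c(Br)cc(Br)c1Br | intermediate
3 | 3,5,6-tribromo-2-methoxybenzaldehyde | O=Cc1c(OC)c(Br)cc(Br)c1Br | intermediate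
4 | 3,5,6-tribromo-2-methoxyphenyl formate (not isolated) | O=COc1c(OC)c(Br)cc(Br)c1Br | intermediate
5 | 3,5,6-tribromo-2-methoxyphenol | Oc1c(OC)c(Br)cc(Br)c1Br | intermediate
6 | ethyl 2-chloroacetoacetate (ethyl 2-chloro-3-oxobutanoate, racemic) | CCOC(=O)C(Cl)C(C)=O | starting material
7 | ethyl 2-(3,5,6-tribromo-2-methoxyphenoxy)-3-oxobutanoate (racemic) | CCOC(=O)C(Oc1c(OC)c(Br)cc(Br)c1Br)C(C)=O | intermediate
8 | acrolein (prop-2-enal) | C=CC=O | starting material
9 | ethyl 2-acetyl-5-oxo-2-(3,5,6-tribromo-2-methoxyphenoxy)pentanoate (racemic, not isolated) | CCOC(=O)C(Oc1c(OC)c(Br)cc(Br)c1Br)(CCC=O)C(C)=O | intermediate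
10 | ethyl 4-hydroxy-2-oxo-1-(3,5,6-tribromo-2-methoxyphenoxy)cyclohexane-1-carboxylate (racemic diastereomer mixture, not isolated) | CCOC(=O)C1(Oc2c(OC)c(Br)cc(Br)c2Br)CCC(O)CC1=O | intermediate
11 | ethyl 1-(3,5,6-tribromo-2-methoxyphenoxy)-2-oxocyclohex-3-ene-1-carboxylate (racemic) | CCOC(=O)C1(Oc2c(OC)c(Br)cc(Br)c2Br)CCC=CC1=O | intermediate
12 | 6-(3,5,6-tribromo-2-methoxyphenoxy)cyclohex-2-en-1-one (racemic) | O=C1C=CCCC1Oc1c(OC)c(Br)cc(Br)c1Br | intermediate
13 | 2-(3,5,6-tribromo-2-methoxyphenoxy)phenol | Oc1ccccc1Oc1c(OC)c(Br)cc(Br)c1Br | intermediate
14 | 4-bromo-2-(3,5,6-tribromo-2-methoxyphenoxy)phenol | Oc1ccc(Br)cc1Oc1c(OC)c(Br)cc(Br)c1Br | intermediate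
15 | 3,4,6-tribromo-2-(5-bromo-2-hydroxyphenoxy)phenol | Oc1ccc(Br)cc1Oc1c(O)c(Br)cc(Br)c1Br | target

Total step count: 9. Longest linear sequence: 9 steps (1 to 15); compounds 6 and 8 enter as purchased materials.

Steps most likely to fail

Step 5. Oligomerization of acrolein or retro-Claisen loss of the acetyl group may outrun bond formation at the crowded, fully substituted carbon, and the aldol closure may stall before dehydration. The fallback sets out from 7 and replaces the conjugate addition by an enolate alkylation with a masked aldehyde. Compound 7 is C-alkylated with 2-(2-bromoethyl)-1,3-dioxolane (Cs2CO3, NaI cat., DMF, 50 °C) to give ethyl 2-acetyl-4-(1,3-dioxolan-2-yl)-2-(3,5,6-tribromo-2-methoxyphenoxy)butanoate F1. Aqueous HCl in THF then releases the aldehyde (keto aldehyde 9) without free acrolein ever being present, and p-TsOH in toluene at 80 °C closes ring A by the same aldol condensation. The fallback returns to the route at 11.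

Step 7. Under the HI formed, elimination of the ring B phenoxide from the dienol may aromatize ring A by loss of the aryloxy group instead of by oxidation, and the electron-rich phenol may be iodinated once formed. The fallback sets out from 12 and installs the extra unsaturation by selenoxide elimination. Kinetic deprotonation at the aryloxy-bearing carbon (LiN(SiMe3)2, THF, −78 °C; the amide is too weak to metalate ring B) and trapping with PhSeBr give 6-(phenylselanyl)-6-(3,5,6-tribromo-2-methoxyphenoxy)cyclohex-2-en-1-one F2. Oxidation with H2O2 and pyridine in CH2Cl2 at 0 °C to rt triggers syn-elimination towards the neighbouring CH2, and enolization of the resulting dienone should give the phenol directly. The fallback returns to the route at 13.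

Step 4. SN2 displacement at a secondary carbon by a phenoxide that is both doubly ortho-substituted and electron-poor may be slow, so that base-induced self-condensation of the chloro keto ester takes over. The fallback sets out from 5 and forms the C–O bond by carbenoid O–H insertion, which depends little on the nucleophilicity or bulk of the phenol. Diazo transfer to ethyl acetoacetate (4-acetamidobenzenesulfonyl azide, Et3N, MeCN) gives ethyl 2-diazo-3-oxobutanoate F3, which is added slowly to 5 and Rh2(OAc)4 (1 mol%) in CH2Cl2 at reflux. The fallback returns to the route at 7.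

Further compounds
F1 | step 5 | ethyl 2-acetyl-4-(1,3-dioxolan-2-yl)-2-(3,5,6-tribromo-2-methoxyphenoxy)butanoate (racemic) | CCOC(=O)C(Oc1c(OC)c(Br)cc(Br)c1Br)(CCC1OCCO1)C(C)=O
F2 | step 7 | 6-(phenylselanyl)-6-(3,5,6-tribromo-2-methoxyphenoxy)cyclohex-2-en-1-one (racemic) | O=C1C=CCCC1([Se]c1ccccc1)Oc1c(OC)c(Br)cc(Br)c1Br
F3 | step 4 | ethyl 2-diazo-3-oxobutanoate | CCOC(=O)C(=[N+]=[N-])C(C)=O
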